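**Retrosynthetic overview**

1. The target is the 4-hydroxybenzoate of a germacra-1(10)E,5E-diene-4,8-diol. Germacrane numbers are used throughout: C1=C10 is the trisubstituted ring olefin (C14 methyl on C10), C4 the tertiary carbinol (C15 methyl), C5=C6 the disubstituted olefin, C7 carries isopropyl, C8 the ester oxygen, C9 is the ring methylene. The aryl ester is attached last at C8–O.
2. The only ring, the cyclodeca-1(10),5-diene, is closed by forming C9–C10. The array C8(OH)–C9H2–C10(CH3)=C1H (E) inside the ring is the retron of a reductive coupling of a 2-alkyne (C14–C10≡C1) with a terminal oxirane (C8–C9). One operation should therefore give the ring, the E-trisubstituted olefin and the free C8 hydroxyl from an acyclic epoxy-enyne.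
3. The acyclic chain is cut at C5=C6 (Julia–Kocienski) into aldehyde 9 (C1–C5, C10, C14, C15) and sulfone 19 (C6–C9). C4 comes from (R)-linalool, whose trisubstituted olefin is cleaved and rebuilt as the methyl alkyne.
4. C7 and C8 are set together by one Evans syn-aldol with chloroacetaldehyde; the chlorohydrin is the latent oxirane.
5. Order of ring formation: oxirane (step 13), then the ten-membered carbocycle (step 14).

Key step: step 14

Remark on the chemistry: (R)-(−)-linalool of high enantiomeric purity is assumed, since it fixes C4 independently of the auxiliary-controlled C7/C8 pair; chloroacetaldehyde is used anhydrous, freshly distilled from the commercial aqueous solution.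

**Route**

Step 1
Reactants: 1 (R)-(−)-linalool, (3R)-3,7-dimethylocta-1,6-dien-3-ol
Product: 2 triethyl{[(3R)-3,7-dimethylocta-1,6-dien-3-yl]oxy}silane
Conditions: Et3SiOTf, 2,6-lutidine, CH2Cl2, −78 → 0 °C
Reagents that add atoms: triethylsilyl trifluoromethanesulfonate, CC[Si](CC)(CC)OS(=O)(=O)C(F)(F)F
Why: Silyl triflate with a hindered pyridine base silylates the tertiary allylic alcohol without ionising it (silyl ether formation); the C4 stereocentre is that of the chiral-pool alcohol and is not touched.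

Step 2
Reactants: 2 triethyl{[(3R)-3,7-dimethylocta-1,6-dien-3-yl]oxy}silane
Product: 4 (4R)-4-methyl-4-[(triethylsilyl)oxy]hex-5-enal, via secondary ozonide 3 (not isolated)
Conditions: O3 (1 equiv), CH2Cl2, −78 °C; then PPh3, −78 °C → rt
Reagents that add atoms: ozone, [O-][O+]=O
Why: Chemoselective ozonolysis with reductive work-up: electrophilic ozone should attack the electron-rich trisubstituted olefin much faster than the vinyl group next to the silyloxy quaternary carbon, which frees the future C1 as an aldehyde.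

Step 3
Reactants: 4 (4R)-4-methyl-4-[(triethylsilyl)oxy]hex-5-enal
Product: 5 triethyl{[(3R)-7,7-dibromo-3-methylhepta-1,6-dien-3-yl]oxy}silane
Conditions: CBr4, PPh3, 2,6-lutidine (buffer), CH2Cl2, 0 °C
Reagents that add atoms: carbon tetrabromide, BrC(Br)(Br)Br
Why: First stage of the Corey–Fuchs sequence (dibromomethylene ylide olefination) on an unhindered aliphatic aldehyde; the buffered ylide conditions leave the silyl ether and the vinyl group alone.

Step 4
Reactants: 5 triethyl{[(3R)-7,7-dibromo-3-methylhepta-1,6-dien-3-yl]oxy}silane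
Product: 7 triethyl{[(3R)-3-methyloct-1-en-6-yn-3-yl]oxy}silane, via lithium acetylide 6 (not isolated)
Conditions: n-BuLi (2.2 equiv), THF, −78 → 0 °C; then MeI, DMPU, −78 °C → rt
Reagents that add atoms: iodomethane, CI
Why: Second stage of the Corey–Fuchs sequence: bromine–lithium exchange, 1,2-shift and deprotonation give the acetylide, which MeI methylates on carbon, so that C10 carries the C14 methyl.

Step 5
Reactants: 7 triethyl{[(3R)-3-methyloct-1-en-6-yn-3-yl]oxy}silane
Product: 9 (2R)-2-methyl-2-[(triethylsilyl)oxy]hept-5-ynal, via 1,2-diol 8 (not isolated)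
Conditions: OsO4 (2 mol %), NaIO4, 2,6-lutidine, dioxane/H2O (3:1), rt
Reagents that add atoms: osmium tetroxide, O=[Os](=O)(=O)=O (catalytic oxygen carrier); sodium periodate, [Na+].[O-]I(=O)(=O)=O (reoxidant and oxygen source)
Why: Johnson–Lemieux cleavage: OsO4 dihydroxylates the only olefin and ignores the internal alkyne, and periodate cleaves the diol to an α-silyloxy aldehyde that cannot enolise because C4 is quaternary.

Step 6
Reactants: 10 (4R)-4-benzyl-1,3-oxazolidin-2-one; 11 3-methylbutanoyl chloride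
Product: 12 (4R)-4-benzyl-3-(3-methylbutanoyl)-1,3-oxazolidin-2-one
Conditions: Et3N, DMAP (cat.), CH2Cl2, 0 °C → rt
Reagents that add atoms: none
Why: DMAP-catalysed N-acylation of the oxazolidinone by the acid chloride, the standard preparation of an Evans imide.

Step 7
Reactants: 12 (4R)-4-benzyl-3-(3-methylbutanoyl)-1,3-oxazolidin-2-one; 13 chloroacetaldehyde
Product: 15 (4R)-4-benzyl-3-[(2R,3R)-4-chloro-3-hydroxy-2-(propan-2-yl)butanoyl]-1,3-oxazolidin-2-one, via Z-boron enolate 14 (not isolated)
Conditions: Bu2BOTf, i-Pr2NEt, CH2Cl2, 0 °C; 13 (anhydrous), −78 → 0 °C; pH 7 buffer, MeOH, 30 % H2O2, 0 °C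
Reagents that add atoms: none
Why: Evans syn-aldol: the Z-boron enolate should react through a closed chair (Zimmerman–Traxler) transition state on the face away from the benzyl group of the (R)-auxiliary, which sets C7 (isopropyl) and C8 (oxygen) as the 2,3-syn (2R,3R) pair; the chloromethyl group is the latent oxirane carbon C9.

Step 8
Reactants: 15 (4R)-4-benzyl-3-[(2R,3R)-4-chloro-3-hydroxy-2-(propan-2-yl)butanoyl]-1,3-oxazolidin-2-one
Product: 16 (2S,3R)-4-chloro-2-(propan-2-yl)butane-1,3-diol
Conditions: LiBH4, MeOH (1 equiv), THF, 0 °C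
Reagents that add atoms: none
Why: Reductive cleavage of the imide by LiBH4 gives the C6 primary alcohol and returns the auxiliary; at 0 °C the chlorohydrin and both stereocentres should stay intact.

Step 9
Reactants: 16 (2S,3R)-4-chloro-2-(propan-2-yl)butane-1,3-diol
Product: 17 (2R,3R)-1-chloro-4-methyl-3-{[(1-phenyl-1H-tetrazol-5-yl)sulfanyl]methyl}pentan-2-ol
Conditions: 1-phenyl-1H-tetrazole-5-thiol, PPh3, DIAD, THF, 0 °C → rt
Reagents that add atoms: 1-phenyl-1H-tetrazole-5-thiol, Sc1nnnn1-c1ccccc1
Why: Mitsunobu thioetherification should select the primary hydroxyl over the hindered secondary chlorohydrin hydroxyl; no stereocentre takes part.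

Step 10
Reactants: 17 (2R,3R)-1-chloro-4-methyl-3-{[(1-phenyl-1H-tetrazol-5-yl)sulfanyl]methyl}pentan-2-ol
Product: 18 (2R,3R)-1-chloro-4-methyl-3-{[(1-phenyl-1H-tetrazol-5-yl)sulfonyl]methyl}pentan-2-ol
Conditions: (NH4)6Mo7O24·4H2O (cat.), 30 % H2O2, EtOH, 0 °C → rt
Reagents that add atoms: hydrogen peroxide, OO
Why: Molybdate-catalysed peroxide oxidation takes the sulfide to the sulfone and should leave the secondary alcohol and the chloride alone.

Step 11
Reactants: 18 (2R,3R)-1-chloro-4-methyl-3-{[(1-phenyl-1H-tetrazol-5-yl)sulfonyl]methyl}pentan-2-ol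
Product: 19 5-({(2R,3R)-4-chloro-2-(propan-2-yl)-3-[(trimethylsilyl)oxy]butyl}sulfonyl)-1-phenyl-1H-tetrazole
Conditions: Me3SiCl, imidazole, CH2Cl2, 0 °C
Reagents that add atoms: chlorotrimethylsilane, C[Si](C)(C)Cl
Why: Silylation masks the hydroxyl so that no alkoxide can close the oxirane or attack the tetrazole during the olefination; trimethylsilyl is chosen because carbonate in methanol removes it later without touching the tertiary triethylsilyl ether.

Step 12
Reactants: 19 5-({(2R,3R)-4-chloro-2-(propan-2-yl)-3-[(trimethylsilyl)oxy]butyl}sulfonyl)-1-phenyl-1H-tetrazole; 9 (2R)-2-methyl-2-[(triethylsilyl)oxy]hept-5-ynal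
Product: 20 {[(2R,3S,4E,6R)-1-chloro-6-methyl-3-(propan-2-yl)-6-[(triethylsilyl)oxy]undec-4-en-9-yn-2-yl]oxy}(trimethyl)silane
Conditions: KN(SiMe3)2 added to 19 + 9, DME, −78 °C → rt
Reagents that add atoms: none
Why: Julia–Kocienski olefination: addition of the sulfonyl carbanion to the non-enolisable aldehyde, Smiles rearrangement and loss of SO2 and tetrazololate should give the E-C5=C6 olefin, favoured by the bulky α-quaternary aldehyde and the potassium counter-ion in DME; C4, C7 and C8 are not affected.

Step 13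
Reactants: 20 {[(2R,3S,4E,6R)-1-chloro-6-methyl-3-(propan-2-yl)-6-[(triethylsilyl)oxy]undec-4-en-9-yn-2-yl]oxy}(trimethyl)silane
Product: 22 triethyl({(6R,7E,9S)-6,10-dimethyl-9-[(2R)-oxiran-2-yl]undec-7-en-2-yn-6-yl}oxy)silane, via chlorohydrin 21 (not isolated)
Conditions: K2CO3, MeOH, 0 °C → rt
Reagents that add atoms: none
Why: Methanolysis of the secondary trimethylsilyl ether and internal Williamson closure (3-exo-tet) of the chlorohydrin alkoxide give the terminal oxirane with retention at C8, because the C8–O bond is never broken; the tertiary triethylsilyl ether should survive carbonate in methanol.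

Step 14
Reactants: 22 triethyl({(6R,7E,9S)-6,10-dimethyl-9-[(2R)-oxiran-2-yl]undec-7-en-2-yn-6-yl}oxy)silane
Product: 23 (1S,2S,3E,5R,8E)-5,9-dimethyl-2-(propan-2-yl)-5-[(triethylsilyl)oxy]cyclodeca-3,8-dien-1-ol
Conditions: Ni(cod)2 (20 mol %), PBu3 (40 mol %), Et3B (4 equiv), toluene, 40 °C, slow addition of 22 (final 0.01 M); aq. NH4Cl
Reagents that add atoms: none
Why: Proposed new method: zerovalent nickel (Ni(cod)2/PBu3) is expected to add oxidatively into the unhindered C9–O bond of the terminal oxirane (SN2-type, assisted by Et3B) to give a nickelaoxetane of divalent nickel; the tethered alkyne then inserts syn into Ni–C9 with C9 bonding to the methyl-bearing alkyne carbon C10, and ethyl transfer from Et3B, β-hydride elimination and C–H reductive elimination place hydrogen on C1 cis to C9 and release the C8 boron alkoxide. The closest known reaction type is the nickel-catalysed reductive coupling of alkynes with terminal epoxides, known intermolecularly and for five- and six-membered ring closures, together with nickel-catalysed alkyne–aldehyde reductive macrocyclisations; a ten-membered, endocyclic version has not been shown. The ten-membered carbocycle is closed in the endo mode at both partners, so that both alkyne carbons and both oxirane carbons become ring members. No new stereocentre is formed: C8 keeps the oxirane configuration because only the C9–O bond is broken, and the E geometry of C1=C10 follows from syn addition of hydrogen and C9 across the alkyne. The step needs regioselectivity at the alkyne (C9–C10 and not C9–C1, which would give a nine-membered ring with an exocyclic ethylidene), attack at the oxirane CH2, and cyclisation in preference to alkyne oligomerisation. These should be secured by the small phosphine, which directs C–C bond formation to the alkyne carbon carrying the smaller methyl group, by the primary oxirane terminus, by the low strain of an (E,E)-cyclodeca-1,6-diene compared with the nine-membered alternative, by the conformational bias of the E-C5=C6 olefin and the quaternary C4, and by slow addition at high dilution.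

Step 15
Reactants: 23 (1S,2S,3E,5R,8E)-5,9-dimethyl-2-(propan-2-yl)-5-[(triethylsilyl)oxy]cyclodeca-3,8-dien-1-ol; 24 4-[(tert-butyldimethylsilyl)oxy]benzoic acid
Product: 25 (1S,2S,3E,5R,8E)-5,9-dimethyl-2-(propan-2-yl)-5-[(triethylsilyl)oxy]cyclodeca-3,8-dien-1-yl 4-[(tert-butyldimethylsilyl)oxy]benzoate
Conditions: DCC, DMAP, CH2Cl2, 0 °C → rt
Reagents that add atoms: none
Why: Steglich esterification of the only free hydroxyl (C8) proceeds at the acyl carbon, so C8 keeps its configuration.

Step 16
Reactants: 25 (1S,2S,3E,5R,8E)-5,9-dimethyl-2-(propan-2-yl)-5-[(triethylsilyl)oxy]cyclodeca-3,8-dien-1-yl 4-[(tert-butyldimethylsilyl)oxy]benzoate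
Product: 26 (1S,2S,3E,5R,8E)-5-hydroxy-5,9-dimethyl-2-(propan-2-yl)cyclodeca-3,8-dien-1-yl 4-hydroxybenzoate (CNP0277965.1)
Conditions: Bu4NF, AcOH, THF, 0 °C → rt
Reagents that add atoms: none
Why: Fluoride should cleave both the phenolic tert-butyldimethylsilyl ether and the tertiary triethylsilyl ether, and the acetic acid buffer avoids base-mediated ester cleavage and acid-promoted ionisation of the tertiary allylic alcohol.

**Compound list**

1 | (R)-(−)-linalool, (3R)-3,7-dimethylocta-1,6-dien-3-ol | CC(C)=CCC[C@@](C)(O)C=C | starting material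
2 | triethyl{[(3R)-3,7-dimethylocta-1,6-dien-3-yl]oxy}silane | CC(C)=CCC[C@@](C)(O[Si](CC)(CC)CC)C=C | intermediate
3 | 3,3-dimethyl-5-{(3R)-3-methyl-3-[(triethylsilyl)oxy]pent-4-en-1-yl}-1,2,4-trioxolane (secondary ozonide, both epimers at the ring carbon) | CC1(C)OOC(CC[C@@](C)(O[Si](CC)(CC)CC)C=C)O1 | intermediate (not isolated)
4 | (4R)-4-methyl-4-[(triethylsilyl)oxy]hex-5-enal | O=CCC[C@@](C)(O[Si](CC)(CC)CC)C=C | intermediate
5 | triethyl{[(3R)-7,7-dibromo-3-methylhepta-1,6-dien-3-yl]oxy}silane | BrC(Br)=CCC[C@@](C)(O[Si](CC)(CC)CC)C=C | intermediate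
6 | {(5R)-5-methyl-5-[(triethylsilyl)oxy]hept-6-en-1-yn-1-yl}lithium (lithium acetylide) | [Li]C#CCC[C@@](C)(O[Si](CC)(CC)CC)C=C | intermediate (not isolated)
7 | triethyl{[(3R)-3-methyloct-1-en-6-yn-3-yl]oxy}silane | CC#CCC[C@@](C)(O[Si](CC)(CC)CC)C=C | intermediate
8 | (3R)-3-methyl-3-[(triethylsilyl)oxy]oct-6-yne-1,2-diol (both C2 epimers) | CC#CCC[C@@](C)(O[Si](CC)(CC)CC)C(O)CO | intermediate (not isolated)
9 | (2R)-2-methyl-2-[(triethylsilyl)oxy]hept-5-ynal | CC#CCC[C@@](C)(O[Si](CC)(CC)CC)C=O | intermediate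
10 | (4R)-4-benzyl-1,3-oxazolidin-2-one | O=C1N[C@H](Cc2ccccc2)CO1 | starting material
11 | 3-methylbutanoyl chloride | CC(C)CC(Cl)=O | starting material
12 | (4R)-4-benzyl-3-(3-methylbutanoyl)-1,3-oxazolidin-2-one | CC(C)CC(=O)N1[C@H](Cc2ccccc2)COC1=O | intermediate
13 | chloroacetaldehyde | ClCC=O | starting material
14 | (4R)-4-benzyl-3-{(1Z)-1-[(dibutylboranyl)oxy]-3-methylbut-1-en-1-yl}-1,3-oxazolidin-2-one (Z-boron enolate) | CC(C)/C=C(\OB(CCCC)CCCC)N1[C@H](Cc2ccccc2)COC1=O | intermediate (not isolated)
15 | (4R)-4-benzyl-3-[(2R,3R)-4-chloro-3-hydroxy-2-(propan-2-yl)butanoyl]-1,3-oxazolidin-2-one | ClC[C@H](O)[C@@H](C(C)C)C(=O)N1[C@H](Cc2ccccc2)COC1=O | intermediate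
16 | (2S,3R)-4-chloro-2-(propan-2-yl)butane-1,3-diol | ClC[C@H](O)[C@@H](C(C)C)CO | intermediate
17 | (2R,3R)-1-chloro-4-methyl-3-{[(1-phenyl-1H-tetrazol-5-yl)sulfanyl]methyl}pentan-2-ol | ClC[C@H](O)[C@@H](C(C)C)CSc1nnnn1-c1ccccc1 | intermediate
18 | (2R,3R)-1-chloro-4-methyl-3-{[(1-phenyl-1H-tetrazol-5-yl)sulfonyl]methyl}pentan-2-ol | ClC[C@H](O)[C@@H](C(C)C)CS(=O)(=O)c1nnnn1-c1ccccc1 | intermediate
19 | 5-({(2R,3R)-4-chloro-2-(propan-2-yl)-3-[(trimethylsilyl)oxy]butyl}sulfonyl)-1-phenyl-1H-tetrazole | ClC[C@H](O[Si](C)(C)C)[C@@H](C(C)C)CS(=O)(=O)c1nnnn1-c1ccccc1 | intermediate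
20 | {[(2R,3S,4E,6R)-1-chloro-6-methyl-3-(propan-2-yl)-6-[(triethylsilyl)oxy]undec-4-en-9-yn-2-yl]oxy}(trimethyl)silane | CC#CCC[C@@](C)(O[Si](CC)(CC)CC)/C=C/[C@H](C(C)C)[C@@H](O[Si](C)(C)C)CCl | intermediate
21 | (2R,3S,4E,6R)-1-chloro-6-methyl-3-(propan-2-yl)-6-[(triethylsilyl)oxy]undec-4-en-9-yn-2-ol | CC#CCC[C@@](C)(O[Si](CC)(CC)CC)/C=C/[C@H](C(C)C)[C@@H](O)CCl | intermediate (not isolated)
22 | triethyl({(6R,7E,9S)-6,10-dimethyl-9-[(2R)-oxiran-2-yl]undec-7-en-2-yn-6-yl}oxy)silane | CC#CCC[C@@](C)(O[Si](CC)(CC)CC)/C=C/[C@H](C(C)C)[C@@H]1CO1 | intermediate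
23 | (1S,2S,3E,5R,8E)-5,9-dimethyl-2-(propan-2-yl)-5-[(triethylsilyl)oxy]cyclodeca-3,8-dien-1-ol | C/C1=C\CC[C@@](C)(O[Si](CC)(CC)CC)/C=C/[C@H](C(C)C)[C@@H](O)C1 | intermediate
24 | 4-[(tert-butyldimethylsilyl)oxy]benzoic acid | O=C(O)c1ccc(O[Si](C)(C)C(C)(C)C)cc1 | starting material
25 | (1S,2S,3E,5R,8E)-5,9-dimethyl-2-(propan-2-yl)-5-[(triethylsilyl)oxy]cyclodeca-3,8-dien-1-yl 4-[(tert-butyldimethylsilyl)oxy]benzoate | C/C1=C\CC[C@@](C)(O[Si](CC)(CC)CC)/C=C/[C@H](C(C)C)[C@@H](OC(=O)c2ccc(O[Si](C)(C)C(C)(C)C)cc2)C1 | intermediate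
26 | (1S,2S,3E,5R,8E)-5-hydroxy-5,9-dimethyl-2-(propan-2-yl)cyclodeca-3,8-dien-1-yl 4-hydroxybenzoate | C/C1=C\CC[C@@](C)(O)/C=C/[C@H](C(C)C)[C@@H](OC(=O)c2ccc(O)cc2)C1 | target

**Totals**

Total step count: 16. Longest linear sequence: 11 steps (10 → 26, steps 6 to 16); the linalool branch (steps 1 to 5) joins at step 12.

**Steps most likely to fail**

1. Step 14 (Proposed new method). What may go wrong: oligomerisation or cyclotrimerisation of the alkyne, and closure through the other alkyne carbon to a nine-membered ring with an exocyclic ethylidene, may outrun the slow oxidative addition of zerovalent nickel to the β-branched oxirane.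
   Fallback, from 22 back to 23, using known chemistry: the oxirane is replaced by an aldehyde, for which nickel-catalysed alkyne–aldehyde reductive macrocyclisation is documented, and the oxidation pattern is repaired afterwards.
   - Hydrolysis of the oxirane of 22 with water under (salen)Co(OAc) catalysis (trivalent cobalt, matched enantiomer, THF, rt) should give the 1,2-diol F1.
   - Me3SiCl/Et3N should give the bis(trimethylsilyl) ether F2.
   - Swern oxidation ((COCl)2, DMSO, CH2Cl2, −78 → −30 °C, then Et3N), which oxidises a primary trimethylsilyl ether directly, should give the α-silyloxy aldehyde F3.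
   - Ni(cod)2/PBu3/Et3B in toluene under slow addition should close the ring to the macrocyclic allylic alcohol F4 (both C9 epimers are usable).
   - K2CO3/MeOH should remove the secondary silyl group to give the 8,9-diol F5.
   - 1,1′-Carbonyldiimidazole (toluene, 60 °C) should give the cyclic carbonate F6.
   - Pd2(dba)3·CHCl3/PBu3 with HCO2H/Et3N (THF, rt) should ionise the allylic C9–O bond to a π-allyl complex of divalent palladium, which loses CO2 and delivers hydride to C9. This should give the homoallylic alcohol 23 with C8 untouched.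

2. Step 12. What may go wrong: addition of the β-branched sulfonyl carbanion to the hindered α-quaternary aldehyde may be slow, which leaves time for self-condensation of the metalated sulfone and for erosion of the E-selectivity.
   Fallback, from 16 (with 9) back to 20: a classical Julia–Lythgoe olefination, in which the olefin geometry is set in a separate reductive elimination.
   - (PhS)2/PBu3 (THF, rt) should convert the primary hydroxyl of 16 into the phenyl sulfide F7.
   - (NH4)6Mo7O24·4H2O/H2O2 should give the phenyl sulfone F8.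
   - Me3SiCl/imidazole should give the silyl ether F9.
   - n-BuLi (THF, −78 °C), then aldehyde 9, then benzoyl chloride should give the β-benzoyloxy sulfone F10 as a diastereomer mixture.
   - SmI2/HMPA (THF, −78 °C) should effect reductive elimination to the E-olefin 20.

3. Step 7. What may go wrong: anhydrous chloroacetaldehyde may polymerise or hydrate before it meets the enolate, and the chlorohydrin may close under the basic oxidative work-up; both lower conversion and diastereomeric purity.
   Fallback, from 12 back to 15: the C9 leaving group is introduced after the aldol.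
   - The same boron aldol with commercial benzyloxyacetaldehyde (O=CCOCc1ccccc1), a stable monomeric aldehyde, should give the benzyl ether aldol adduct F11.
   - Hydrogenolysis (H2, Pd(OH)2/C, EtOAc) should give the diol imide F12.
   - Selective chlorination of the primary hydroxyl (PPh3, N-chlorosuccinimide, CH2Cl2, 0 °C; Appel-type) should give 15.

**Further compounds**

F1 | step 14 | (2R,3S,4E,6R)-6-methyl-3-(propan-2-yl)-6-[(triethylsilyl)oxy]undec-4-en-9-yne-1,2-diol | CC#CCC[C@@](C)(O[Si](CC)(CC)CC)/C=C/[C@H](C(C)C)[C@@H](O)CO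
F2 | step 14 | 1,2-bis(trimethylsilyl) ether of F1 | CC#CCC[C@@](C)(O[Si](CC)(CC)CC)/C=C/[C@H](C(C)C)[C@@H](O[Si](C)(C)C)CO[Si](C)(C)C
F3 | step 14 | (2R,3S,4E,6R)-6-methyl-3-(propan-2-yl)-6-[(triethylsilyl)oxy]-2-[(trimethylsilyl)oxy]undec-4-en-9-ynal | CC#CCC[C@@](C)(O[Si](CC)(CC)CC)/C=C/[C@H](C(C)C)[C@@H](O[Si](C)(C)C)C=O
F4 | step 14 | macrocyclic allylic alcohol: 23 with an additional hydroxyl at C9 (both epimers) and a trimethylsilyl ether at C8 | C/C1=C\CC[C@@](C)(O[Si](CC)(CC)CC)/C=C/[C@H](C(C)C)[C@@H](O[Si](C)(C)C)C1O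
F5 | step 14 | macrocyclic 8,9-diol: 23 with an additional hydroxyl at C9 (both epimers) | C/C1=C\CC[C@@](C)(O[Si](CC)(CC)CC)/C=C/[C@H](C(C)C)[C@@H](O)C1O
F6 | step 14 | 8,9-cyclic carbonate of F5 | C/C1=C\CC[C@@](C)(O[Si](CC)(CC)CC)/C=C/[C@H](C(C)C)[C@@H](OC(=O)O2)C12
F7 | step 12 | (2R,3R)-1-chloro-4-methyl-3-[(phenylsulfanyl)methyl]pentan-2-ol | ClC[C@H](O)[C@@H](C(C)C)CSc1ccccc1
F8 | step 12 | (2R,3R)-1-chloro-4-methyl-3-[(phenylsulfonyl)methyl]pentan-2-ol | ClC[C@H](O)[C@@H](C(C)C)CS(=O)(=O)c1ccccc1
F9 | step 12 | {[(2R,3R)-1-chloro-4-methyl-3-[(phenylsulfonyl)methyl]pentan-2-yl]oxy}(trimethyl)silane | ClC[C@H](O[Si](C)(C)C)[C@@H](C(C)C)CS(=O)(=O)c1ccccc1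
F10 | step 12 | β-benzoyloxy sulfone from F9 and 9 (mixture at the two new centres C5 and C6) | CC#CCC[C@@](C)(O[Si](CC)(CC)CC)C(OC(=O)c1ccccc1)C([C@H](C(C)C)[C@@H](O[Si](C)(C)C)CCl)S(=O)(=O)c1ccccc1
F11 | step 7 | (4R)-4-benzyl-3-[(2R,3R)-4-(benzyloxy)-3-hydroxy-2-(propan-2-yl)butanoyl]-1,3-oxazolidin-2-one | C(OC[C@H](O)[C@@H](C(C)C)C(=O)N1[C@H](Cc2ccccc2)COC1=O)c1ccccc1
F12 | step 7 | (4R)-4-benzyl-3-[(2R,3R)-3,4-dihydroxy-2-(propan-2-yl)butanoyl]-1,3-oxazolidin-2-one | OC[C@H](O)[C@@H](C(C)C)C(=O)N1[C@H](Cc2ccccc2)COC1=O
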